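## Structural features

- **Numbering.** C1 is the carboxyl carbon and the main chain runs C1 to C17, with phenyl on C17. The only ring is the 1,2-dioxolane O1–O2–C3–C4–C5, with O2 on C3 and O1 on C5.
- **Ring centres.** C3 (CH3, C2H2–CO2H) and C5 (CH3, C6 chain) are both fully substituted. In the (3R,5S) isomer the two long arms are trans, so the acetic acid arm is cis to the C5 methyl and the C3 methyl is cis to the C6 chain.
- **Chain.** C7 (S) and C9 (R) form an anti-1,3-dimethyl pair, followed by eight CH2 groups and phenyl. C3, C5, C7 and C9 each carry a methyl in a 1,3 relationship, and the chain has no heteroatom that could direct a reagent.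
- **Fragile groups.** The O–O bond is sensitive to phosphines, sulfides, low-valent metals and carbanions. The β-peroxy ester or acid can open at O2–C3 by retro-Michael reaction under base.
- **Real difficulty.** Each of the two tetrasubstituted C–O stereocentres must distinguish one CH3 from two CH2 groups. Tertiary C–OO bonds are usually made through planar radicals or cations that lose this information, and C5 has no functional handle.
- **Feature exploited by the key step.** C3 is bound to ring oxygen O2, so a cation at C3 is an O2-stabilised peroxycarbenium ion. It sits 1,3 to C5 inside the ring, so the CH3/C6 pair on C5 differentiates its two faces, and the missing C1–C2 arm is an acetate enolate equivalent.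
- **Route in one sentence.** The acyclic β-silylperoxy ketone 12 closes the O2–C3 bond, ionises to the planar C3 peroxycarbenium ion, and is captured at C3 by ketene acetal 13.

## Logic of the disconnections

**17 to 16.** Only the acyl C1–O bond changes, from acid to methyl ester. The ester is what the commercial acetate equivalent delivers. The forward step must hydrolyse it without opening O2–C3 by β-elimination.

**16 to 12 and 13.**
- Bonds cut: the exocyclic C2–C3 bond and the ring bond O2–C3.
- Reason: C3 is the only carbon that can carry a stabilised positive charge next to the peroxide, and the arm is a two-carbon nucleophile.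
- Gain: the ring, one quaternary stereocentre and the arm all disappear, leaving an acyclic ketone whose only ring stereocentre is C5.
- Demand: ring closure must come before C–C bond formation, attack must be face-selective under control of C5, and the O–O bond must survive a Lewis acid.

**12 to 10 (through 11).** No skeletal bond is cut. C3=O goes back to C3–OH and O2–Si to O2–H. This places an oxygen on C3 that can be traced to a strained ether. The forward steps must tell the hydroperoxide from the alcohol and oxidise without a reducing by-product.

**10 to 9.**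
- Bond cut: C5–O1. C5 is reconnected to the oxygen on C3, giving a temporary four-membered ring that is absent from the target.
- Reason: ring strain allows hydrogen peroxide to enter at a quaternary carbon with inversion, so O–O arrives intact and C5 is derived from a carbinol centre.
- Gain: the peroxide disappears from every earlier intermediate.
- Demand: attack at C5 rather than C3, and bond breaking that stays coupled to bond making.

**9 to 8.** The O–C3 bond of the temporary ring is cut, giving a tertiary homoallylic alcohol. The C3 methyl becomes the terminal CH2 of a vinyl group. The forward step must be a Markovnikov, four-membered hydroalkoxylation. The configuration created at C3 does not matter because C3 becomes a carbonyl carbon later.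

**8 to 7.** The C3–C4 bond is cut, giving a 2,2-disubstituted epoxide and a vinyl nucleophile. The C5–O bond is untouched, so C5 is carried over unchanged. The nucleophile must attack only the CH2 terminus.

**7 to 6.** The C4–C5 and C4–O bonds are cut (methylene transfer). C5 becomes the carbonyl carbon of a methyl ketone, which is the situation in which CH3 and CH2R differ most for a chiral catalyst. The catalyst must override the remote C7 centre.

**6 to 5.** The C7–CH3 bond is cut, giving an E-enone. C7 becomes a prochiral β-carbon. The forward step needs 1,4-regioselectivity and ligand control to give the anti relationship to C9.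

**5 to 4.** The C6=C7 bond is cut (carbonyl olefination). Only E-selectivity is required.

**4 to 1 and 2 (through 3).** The C12–C13 bond is cut as an alkene. C9 then comes from the chiral pool and the arene terminus from a commercial alkene. The forward steps need a productive exchange at a trisubstituted alkene and a hydrogenation that leaves the aldehyde alone.

## Other disconnections considered

Alternative 1: (the first that comes to mind)
- Cut: O2–C3 only.
- Forward key step: 5-exo-trig conjugate addition of the C5 hydroperoxide of A1 to its enoate, with A1 made by cobalt-catalysed Mukaiyama–Isayama peroxidation of dienoate A2.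
- Grounds for rejection: C5 would arise from a planar tertiary radical that dioxygen can approach from either face, with nothing nearby except alkyl groups. The conjugate addition is reversible under the basic conditions it needs, and its two transition states differ only in where CH3 and CH2 lie. All four ring diastereomers should therefore be expected, and they differ from each other only far from the chain centres. The chosen plan derives C5 stereospecifically and forms C3 irreversibly.

Alternative 2:
- Cut: C3–C4 and C5–O1.
- Forward key step: [3+2] annulation of the silylperoxycarbenium ion from A3 with alkene A4.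
- Merit: this is the shortest and most convergent plan, since it joins both fragments and makes both quaternary centres at once.
- Grounds for rejection: C3 is attacked as an acyclic cation with no stereocentre near it, and C5 passes through an open tertiary carbocation. The only resident control is the all-alkyl C7 centre. Step economy favours this plan, but stereocontrol at both ring centres does not.

Alternative 3:
- Cut: O2–C3, with the carboxylate as nucleofuge.
- Forward key step: 5-exo-tet invertive opening of the β-lactone in A5 by the C5 hydroperoxide, which would set C3 stereospecifically and reveal the free acid.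
- Grounds for rejection: it requires a configurationally defined C5 hydroperoxide next to an already quaternary C3. The stereospecific entries to a tertiary hydroperoxide (opening of a strained ether at C5) leave a hydroxyl on C3 or C4, which cannot coexist with that C3. C5 would therefore fall back on radical peroxidation. The β,β-disubstituted lactone is also prone to ionisation and loss of CO2 under the acid that the closure needs. The plan solves C3 but not C5.

Key step: step 11

Assumption: the sense of induction in the two catalyst-controlled steps (4 and 5) is fixed by the ligand enantiomer. The enantiomers written are those expected to give 4S in 6 and 2R in 7, and the mirror-image ligand would be used if the sense were opposite.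

## Steps

Step 1
Reactants: 1 (R)-citronellal; 2 6-phenylhex-1-ene
Product: 3 (3R)-3-methyl-11-phenylundec-6-enal (E/Z mixture)
Conditions: 2 (3 equiv), second-generation Grubbs catalyst RuCl2(=CHPh)(PCy3)(H2IMes) (3 mol %), CH2Cl2, 40 °C
Reagents that add atoms: none
Why: Olefin cross metathesis exchanges the isopropylidene end of 1 for the phenylpentylidene end of 2 and is driven by loss of a volatile alkene; C9 is remote and untouched, and the alkene geometry is irrelevant because the double bond is hydrogenated next.

Step 2
Reactants: 3 (3R)-3-methyl-11-phenylundec-6-enal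
Product: 4 (3R)-3-methyl-11-phenylundecanal
Conditions: H2 (1 atm), Pd/C, EtOAc, rt
Reagents that add atoms: none
Why: Heterogeneous catalytic hydrogenation of an unhindered disubstituted alkene should be much faster than reduction of the aliphatic aldehyde or the arene under these mild conditions.

Step 3
Reactants: 4 (3R)-3-methyl-11-phenylundecanal
Product: 5 (3E,6R)-6-methyl-14-phenyltetradec-3-en-2-one
Conditions: Ph3P=CHC(O)CH3, toluene, 80 °C
Reagents that add atoms: 1-(triphenyl-λ5-phosphanylidene)propan-2-one CC(=O)C=P(c1ccccc1)(c1ccccc1)c1ccccc1
Why: Wittig olefination with a stabilised ylide should give the E-enone; the neutral conditions do not affect the β-stereocentre C9.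

Step 4
Reactants: 5 (3E,6R)-6-methyl-14-phenyltetradec-3-en-2-one
Product: 6 (4S,6R)-4,6-dimethyl-14-phenyltetradecan-2-one
Conditions: MeMgBr (1.2 equiv), CuBr·SMe2 (5 mol %), (S)-1-[(R)-2-(diphenylphosphino)ferrocenyl]ethyldicyclohexylphosphine (6 mol %), t-BuOMe, −75 °C; then H2O
Reagents that add atoms: methylmagnesium bromide C[Mg]Br
Why: Copper-catalysed asymmetric conjugate addition of a Grignard reagent to an acyclic enone; the ferrocenyl diphosphine selects the face of C7, so C7 (S, anti to C9) is set by the catalyst and not by the remote C9 methyl group.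

Step 5
Reactants: 6 (4S,6R)-4,6-dimethyl-14-phenyltetradecan-2-one
Product: 7 (2R)-2-[(2S,4R)-2,4-dimethyl-12-phenyldodecyl]-2-methyloxirane
Conditions: Me3S(O)I, NaH, THF (ylide pre-formed); LaLi3[(R)-binaphthoxide]3 (5 mol %), tris(2,4,6-trimethoxyphenyl)phosphine oxide (5 mol %), 5 Å MS, THF, rt
Reagents that add atoms: trimethylsulfoxonium iodide C[S+](C)(C)=O.[I-]
Why: Catalytic asymmetric Corey–Chaykovsky epoxidation of a methyl ketone; the lanthanum–lithium binaphthoxide binds ketone and ylide together and distinguishes CH3 from CH2R, which sets C5 as the carbinol-type centre (2R) that step 8 inverts.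

Step 6
Reactants: 7 (2R)-2-[(2S,4R)-2,4-dimethyl-12-phenyldodecyl]-2-methyloxirane
Product: 8 (4S,6S,8R)-4,6,8-trimethyl-16-phenylhexadec-1-en-4-ol
Conditions: CH2=CHMgBr (2 equiv), CuI (10 mol %), THF, −30 to 0 °C; then H2O
Reagents that add atoms: vinylmagnesium bromide C=C[Mg]Br
Why: Copper-catalysed SN2 opening of a 2,2-disubstituted epoxide occurs at the unsubstituted CH2 (C4); the C5–O bond is not touched, so C5 keeps its geometry and only the descriptor changes, through a change of priorities.

Step 7
Reactants: 8 (4S,6S,8R)-4,6,8-trimethyl-16-phenylhexadec-1-en-4-ol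
Product: 9 (2R,4RS)-2-[(2S,4R)-2,4-dimethyl-12-phenyldodecyl]-2,4-dimethyloxetane
Conditions: [N,N′-bis(3,5-di-tert-butylsalicylidene)-1,1,2,2-tetramethylethane-1,2-diaminato]cobalt (3 mol %), N-fluoro-2,4,6-trimethylpyridinium triflate, (Me2SiH)2O, PhCF3, rt
Reagents that add atoms: none
Why: Cobalt-hydride hydrogen-atom transfer with radical–polar crossover (Mukaiyama-type hydroalkoxylation, known to cycloisomerise homoallylic alcohols to oxetanes) places H on the terminal carbon, and the tertiary hydroxyl displaces cobalt at C3 in a 4-exo closure favoured by the geminal substitution at C5; C5 is untouched and the new C3 centre is erased in step 10.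

Step 8
Reactants: 9 (2R,4RS)-2-[(2S,4R)-2,4-dimethyl-12-phenyldodecyl]-2,4-dimethyloxetane
Product: 10 (2RS,4S,6S,8R)-4-hydroperoxy-4,6,8-trimethyl-16-phenylhexadecan-2-ol
Conditions: H2O2 (anhydrous, in Et2O, excess), TMSOTf (0.2 equiv), Et2O, −78 to −20 °C
Reagents that add atoms: hydrogen peroxide OO
Why: Lewis-acid perhydrolysis of an oxetane; the silylated ring oxygen leaves from the carbon that best carries positive charge (C5), and strain release keeps C–O cleavage coupled to back-side attack of H2O2, so C5 should be inverted to the configuration of the target while the O–O unit enters intact.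

Step 9
Reactants: 10 (2RS,4S,6S,8R)-4-hydroperoxy-4,6,8-trimethyl-16-phenylhexadecan-2-ol
Product: 11 (2RS,4S,6S,8R)-4,6,8-trimethyl-16-phenyl-4-[(triethylsilyl)peroxy]hexadecan-2-ol
Conditions: Et3SiCl (1.05 equiv), imidazole, CH2Cl2, −30 °C
Reagents that add atoms: chlorotriethylsilane CC[Si](Cl)(CC)CC
Why: Chemoselective silylation; the hydroperoxide is several pKa units more acidic than the secondary alcohol, is an α-effect nucleophile, and its OH lies one atom away from the crowded carbon, so one equivalent of silyl chloride should react there first.

Step 10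
Reactants: 11 (2RS,4S,6S,8R)-4,6,8-trimethyl-16-phenyl-4-[(triethylsilyl)peroxy]hexadecan-2-ol
Product: 12 (4S,6S,8R)-4,6,8-trimethyl-16-phenyl-4-[(triethylsilyl)peroxy]hexadecan-2-one
Conditions: Dess–Martin periodinane, CH2Cl2, 0 °C
Reagents that add atoms: none
Why: Dess–Martin oxidation is neutral and forms no sulfide or low-valent metal that could reduce the peroxide; both C3 epimers converge on one ketone, and the near-neutral medium avoids β-elimination of the peroxide.

Step 11
Reactants: 12 (4S,6S,8R)-4,6,8-trimethyl-16-phenyl-4-[(triethylsilyl)peroxy]hexadecan-2-one; 13 1-(tert-butyldimethylsilyloxy)-1-methoxyethene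
Product: 16 methyl 2-{(3R,5S)-5-[(2S,4R)-2,4-dimethyl-12-phenyldodecyl]-3,5-dimethyl-1,2-dioxolan-3-yl}acetate, via 3-triethylsilyloxy-1,2-dioxolane 14 (not isolated), via peroxycarbenium triflate 15 (not isolated)
Conditions: 13 (2.5 equiv), TMSOTf (0.2 equiv), CH2Cl2, −78 to −40 °C
Reagents that add atoms: none
Why: Silyl triflate activates the C3 ketone of 12, the silylated terminal peroxide oxygen O2 adds to it in a 5-exo-trig closure, and the silyl group passes to the former carbonyl oxygen, giving 14 as an inconsequential mixture of C3 epimers. A second silylation expels a disiloxane and leaves the planar, O2-stabilised peroxycarbenium ion 15, so both epimers converge on one intermediate. Ketene acetal 13 then forms the C2–C3 bond irreversibly and releases silyl triflate, which closes the catalytic cycle. The closest known reaction type is the Lewis-acid substitution of 3-alkoxy-1,2-dioxolanes and other peroxyketals by silyl ketene acetals and allylsilanes (Mukaiyama-type alkylation). C3 is controlled by C5: in the envelope of 15 the β-branched C6 chain should lie pseudoequatorial and the C5 methyl pseudoaxial, so attack from inside the envelope, past the small methyl group and away from the chain, places CH2CO2Me trans to C6, which is 3R. The step needs the cyclic cation to win over direct aldol addition to the open ketone, which is secured because the five-membered intramolecular closure should be faster than any bimolecular attack on a hindered methyl ketone at −78 °C. It also needs the O–O bond to survive, which is helped by the absence of hydrogen on C3 and C5 and by a catalytic, non-reducing Lewis acid.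

Step 12
Reactants: 16 methyl 2-{(3R,5S)-5-[(2S,4R)-2,4-dimethyl-12-phenyldodecyl]-3,5-dimethyl-1,2-dioxolan-3-yl}acetate
Product: 17 2-{(3R,5S)-5-[(2S,4R)-2,4-dimethyl-12-phenyldodecyl]-3,5-dimethyl-1,2-dioxolan-3-yl}acetic acid (target)
Conditions: LiOH, THF–H2O, 0 °C to rt; then 1 M HCl
Reagents that add atoms: lithium hydroxide [Li+].[OH-]
Why: Saponification of an unhindered methyl ester; the di-tert-alkyl peroxide has no α-hydrogen for base-induced cleavage, and once the carboxylate forms, α-deprotonation and retro-Michael opening at C3 are disfavoured, so no stereocentre should be disturbed.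

## Compound list

1 | (R)-citronellal, (3R)-3,7-dimethyloct-6-enal | C[C@H](CCC=C(C)C)CC=O | starting material
2 | 6-phenylhex-1-ene | C=CCCCCc1ccccc1 | starting material
3 | (3R)-3-methyl-11-phenylundec-6-enal (E/Z) | C[C@H](CCC=CCCCCc1ccccc1)CC=O | intermediate
4 | (3R)-3-methyl-11-phenylundecanal | C[C@H](CCCCCCCCc1ccccc1)CC=O | intermediate
5 | (3E,6R)-6-methyl-14-phenyltetradec-3-en-2-one | C[C@H](CCCCCCCCc1ccccc1)C/C=C/C(C)=O | intermediate
6 | (4S,6R)-4,6-dimethyl-14-phenyltetradecan-2-one | C[C@H](CCCCCCCCc1ccccc1)C[C@H](C)CC(C)=O | intermediate
7 | (2R)-2-[(2S,4R)-2,4-dimethyl-12-phenyldodecyl]-2-methyloxirane | C[C@H](CCCCCCCCc1ccccc1)C[C@H](C)C[C@]1(C)CO1 | intermediate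
8 | (4S,6S,8R)-4,6,8-trimethyl-16-phenylhexadec-1-en-4-ol | C[C@H](CCCCCCCCc1ccccc1)C[C@H](C)C[C@](O)(C)CC=C | intermediate
9 | (2R,4RS)-2-[(2S,4R)-2,4-dimethyl-12-phenyldodecyl]-2,4-dimethyloxetane | C[C@H](CCCCCCCCc1ccccc1)C[C@H](C)C[C@]1(C)CC(C)O1 | intermediate
10 | (2RS,4S,6S,8R)-4-hydroperoxy-4,6,8-trimethyl-16-phenylhexadecan-2-ol | C[C@H](CCCCCCCCc1ccccc1)C[C@H](C)C[C@@](OO)(C)CC(C)O | intermediate
11 | (2RS,4S,6S,8R)-4,6,8-trimethyl-16-phenyl-4-[(triethylsilyl)peroxy]hexadecan-2-ol | C[C@H](CCCCCCCCc1ccccc1)C[C@H](C)C[C@@](OO[Si](CC)(CC)CC)(C)CC(C)O | intermediate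
12 | (4S,6S,8R)-4,6,8-trimethyl-16-phenyl-4-[(triethylsilyl)peroxy]hexadecan-2-one | C[C@H](CCCCCCCCc1ccccc1)C[C@H](C)C[C@@](OO[Si](CC)(CC)CC)(C)CC(C)=O | intermediate
13 | 1-(tert-butyldimethylsilyloxy)-1-methoxyethene | C=C(OC)O[Si](C)(C)C(C)(C)C | starting material
14 | (3RS,5S)-5-[(2S,4R)-2,4-dimethyl-12-phenyldodecyl]-3,5-dimethyl-3-(triethylsilyloxy)-1,2-dioxolane | C[C@H](CCCCCCCCc1ccccc1)C[C@H](C)C[C@@]1(C)CC(C)(O[Si](CC)(CC)CC)OO1 | intermediate
15 | (5S)-5-[(2S,4R)-2,4-dimethyl-12-phenyldodecyl]-3,5-dimethyl-1,2-dioxolan-3-ylium trifluoromethanesulfonate | C[C@H](CCCCCCCCc1ccccc1)C[C@H](C)C[C@@]1(C)CC(C)=[O+]O1.[O-]S(=O)(=O)C(F)(F)F | intermediate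
16 | methyl 2-{(3R,5S)-5-[(2S,4R)-2,4-dimethyl-12-phenyldodecyl]-3,5-dimethyl-1,2-dioxolan-3-yl}acetate | C[C@H](CCCCCCCCc1ccccc1)C[C@H](C)C[C@@]1(C)C[C@](C)(CC(=O)OC)OO1 | intermediate
17 | 2-{(3R,5S)-5-[(2S,4R)-2,4-dimethyl-12-phenyldodecyl]-3,5-dimethyl-1,2-dioxolan-3-yl}acetic acid | C[C@H](CCCCCCCCc1ccccc1)C[C@H](C)C[C@@]1(C)C[C@](C)(CC(=O)O)OO1 | target

## Step count and least certain steps

Total step count: 12. Longest linear sequence: 12 steps, from 1 to 17.

**Step 11 (key step).**
- Most likely failure: insufficient discrimination between the two faces of the cation, because the controlling groups on C5 differ only as CH3 and CH2R.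
- Next most likely: consumption of the ketene acetal by aldol addition to the still-open ketone if silyl transfer and closure are slow, and acid-induced heterolysis of the O–O bond.
- Fallback: it sets out from 12 and returns at 17, and it changes the leaving group, the nucleophile class and the endgame. Compound 12 is desilylated and ketalised with TsOH in MeOH to the isolated 3-methoxy-1,2-dioxolane F1. TiCl4-mediated Hosomi–Sakurai allylation with allyltrimethylsilane gives the 3-allyl-1,2-dioxolane F2. Ozonolysis with Me2S work-up gives the dioxolanyl acetaldehyde F3. Pinnick oxidation (NaClO2) then gives 17 directly and avoids the basic step 12.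

**Step 8.**
- Most likely failure: partial ionisation to a free tertiary cation before hydrogen peroxide arrives. This would erode the configuration at C5 and open the way to elimination, because a dialkyl-substituted quaternary carbon sits at the border between the two substitution mechanisms.
- Fallback: it sets out from 7 and returns at 12, and it uses the more strained three-membered ring followed by a carbon homologation. H3PMo12O40-catalysed perhydrolysis of the epoxide at C5 gives the β-hydroxy hydroperoxide F4. Peroxide-selective silylation gives the silylperoxy alcohol F5. Dess–Martin oxidation gives the α-silylperoxy aldehyde F6. Wittig reaction with Ph3P=C(OMe)CH3 gives the enol ether F7. Hydrolysis on oxalic acid-doped silica gives 12.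

**Step 7.**
- Most likely failure: the four-membered closure is outrun by alkene isomerisation, by simple reduction, or by fluoride capture of the organocobalt intermediate, because 4-exo displacement by a hindered tertiary alcohol is slow.
- Fallback: it sets out from 8 and returns at 9, and it replaces the radical–polar closure with a classical Williamson closure. Oxymercuration–demercuration (Hg(OAc)2, then NaBH4) gives the 1,3-diol F8. Selective mesylation of the secondary hydroxyl gives the hydroxy mesylate F9. KOt-Bu in THF closes the ring to 9.

**Step 4.**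
- Most likely failure: competing 1,2-addition of the small, hard methyl Grignard reagent to the methyl ketone, and lower face selectivity than with larger Grignard reagents.
- Fallback: it sets out from 4 and returns at 6, and it changes the acceptor class. Wittig reaction of 4 with Ph3P=CHC(O)SEt gives the unsaturated thioester F10. The same copper/ferrocenyl diphosphine system adds MeMgBr to give the β-methyl thioester F11. Me2CuLi then converts the thioester into methyl ketone 6.

**Step 9.**
- Most likely failure: loss of chemoselectivity through silylation of the secondary alcohol or silyl migration from peroxide to alcohol, since both sites are nucleophilic oxygens.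
- Fallback: it sets out from 10 and returns at 16, and it uses an acetal-type peroxide protection with a stepwise ring closure. Acid-catalysed addition of the hydroperoxide to 2-methoxypropene (pyridinium tosylate) gives the peroxyketal alcohol F12. Dess–Martin oxidation gives the peroxyketal ketone F13. TsOH in MeOH removes the ketal and closes the ring to the 3-methoxy-1,2-dioxolane F1, which is alkylated with 13 and TMSOTf to give 16.

## Further compounds

F1 | step 11 | (3RS,5S)-5-[(2S,4R)-2,4-dimethyl-12-phenyldodecyl]-3-methoxy-3,5-dimethyl-1,2-dioxolane | C[C@H](CCCCCCCCc1ccccc1)C[C@H](C)C[C@@]1(C)CC(C)(OC)OO1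
F2 | step 11 | (3S,5S)-5-[(2S,4R)-2,4-dimethyl-12-phenyldodecyl]-3,5-dimethyl-3-(prop-2-en-1-yl)-1,2-dioxolane | C[C@H](CCCCCCCCc1ccccc1)C[C@H](C)C[C@@]1(C)C[C@](C)(CC=C)OO1
F3 | step 11 | 2-{(3R,5S)-5-[(2S,4R)-2,4-dimethyl-12-phenyldodecyl]-3,5-dimethyl-1,2-dioxolan-3-yl}acetaldehyde | C[C@H](CCCCCCCCc1ccccc1)C[C@H](C)C[C@@]1(C)C[C@](C)(CC=O)OO1
F4 | step 8 | (2S,4S,6R)-2-hydroperoxy-2,4,6-trimethyl-14-phenyltetradecan-1-ol | C[C@H](CCCCCCCCc1ccccc1)C[C@H](C)C[C@@](OO)(C)CO
F5 | step 8 | (2S,4S,6R)-2,4,6-trimethyl-14-phenyl-2-[(triethylsilyl)peroxy]tetradecan-1-ol | C[C@H](CCCCCCCCc1ccccc1)C[C@H](C)C[C@@](OO[Si](CC)(CC)CC)(C)CO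
F6 | step 8 | (2S,4S,6R)-2,4,6-trimethyl-14-phenyl-2-[(triethylsilyl)peroxy]tetradecanal | C[C@H](CCCCCCCCc1ccccc1)C[C@H](C)C[C@@](OO[Si](CC)(CC)CC)(C)C=O
F7 | step 8 | (4S,6S,8R)-2-methoxy-4,6,8-trimethyl-16-phenyl-4-[(triethylsilyl)peroxy]hexadec-2-ene (E/Z) | C[C@H](CCCCCCCCc1ccccc1)C[C@H](C)C[C@@](OO[Si](CC)(CC)CC)(C)C=C(C)OC
F8 | step 7 | (2RS,4R,6S,8R)-4,6,8-trimethyl-16-phenylhexadecane-2,4-diol | C[C@H](CCCCCCCCc1ccccc1)C[C@H](C)C[C@](O)(C)CC(C)O
F9 | step 7 | (2RS,4R,6S,8R)-4-hydroxy-4,6,8-trimethyl-16-phenylhexadecan-2-yl methanesulfonate | C[C@H](CCCCCCCCc1ccccc1)C[C@H](C)C[C@](O)(C)CC(C)OS(C)(=O)=O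
F10 | step 4 | S-ethyl (2E,5R)-5-methyl-13-phenyltridec-2-enethioate | C[C@H](CCCCCCCCc1ccccc1)C/C=C/C(=O)SCC
F11 | step 4 | S-ethyl (3S,5R)-3,5-dimethyl-13-phenyltridecanethioate | C[C@H](CCCCCCCCc1ccccc1)C[C@H](C)CC(=O)SCC
F12 | step 9 | (2RS,4S,6S,8R)-4-[(2-methoxypropan-2-yl)peroxy]-4,6,8-trimethyl-16-phenylhexadecan-2-ol | C[C@H](CCCCCCCCc1ccccc1)C[C@H](C)C[C@@](OOC(C)(C)OC)(C)CC(C)O
F13 | step 9 | (4S,6S,8R)-4-[(2-methoxypropan-2-yl)peroxy]-4,6,8-trimethyl-16-phenylhexadecan-2-one | C[C@H](CCCCCCCCc1ccccc1)C[C@H](C)C[C@@](OOC(C)(C)OC)(C)CC(C)=O
A1 | alternative 1 | methyl (2E,7S,9R)-5-hydroperoxy-3,5,7,9-tetramethyl-17-phenylheptadec-2-enoate (C5 undefined) | C[C@H](CCCCCCCCc1ccccc1)C[C@H](C)CC(C)(OO)C/C(C)=C/C(=O)OC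
A2 | alternative 1 | methyl (2E,7S,9R)-3,7,9-trimethyl-5-methylidene-17-phenylheptadec-2-enoate | C[C@H](CCCCCCCCc1ccccc1)C[C@H](C)CC(=C)C/C(C)=C/C(=O)OC
A3 | alternative 2 | methyl 3-methoxy-3-[(triethylsilyl)peroxy]butanoate | COC(=O)CC(C)(OC)OO[Si](CC)(CC)CC
A4 | alternative 2 | (4S,6R)-2,4,6-trimethyl-14-phenyltetradec-1-ene | C[C@H](CCCCCCCCc1ccccc1)C[C@H](C)CC(C)=C
A5 | alternative 3 | (4S)-4-[(2S,4S,6R)-2-hydroperoxy-2,4,6-trimethyl-14-phenyltetradecyl]-4-methyloxetan-2-one | C[C@H](CCCCCCCCc1ccccc1)C[C@H](C)C[C@@](OO)(C)C[C@@]1(C)CC(=O)O1
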